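Its constants were set for the occasion; the result is computed.

The first step's rate constant is larger in maple at 50 °C than in oak at −40 °C by a factor of 63700, so we ask of each flask how far its opening rate could carry it in the time.

    starting material + partner ⇌ target (K1 = 5.2 L mol⁻¹, k1 = 8.35 × 10⁻⁴ L mol⁻¹ s⁻¹, Ea1 = 77.0 kJ mol⁻¹, ΔH1 = −25.0 kJ mol⁻¹)
    second substrate + partner ⇌ second product (K2 = 2.57 L mol⁻¹, k2 = 0.00108 L mol⁻¹ s⁻¹, Ea2 = 71.0 kJ mol⁻¹, ΔH2 = −90.0 kJ mol⁻¹)
    partner ⇌ dormant form (K3 = 0.619, k3 = 3.89 × 10⁻⁵ s⁻¹, Ea3 = 86.0 kJ mol⁻¹, ΔH3 = 0 kJ mol⁻¹)
    (constants at 20 °C)

| flask | starting material | partner | second substrate | temperature | time |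
|---|---|---|---|---|---|
| cedar | 0.20 M | 2.00 equiv | 1.00 equiv | −10 °C | 8.0 h |
| oak | 0.20 M | 2.00 equiv | 1.00 equiv | −40 °C | 8.0 h |
| maple | 0.20 M | 2.00 equiv | 1.00 equiv | 50 °C | 8.0 h |
| ash | 0.20 M | 2.00 equiv | 1.00 equiv | 20 °C | 8.0 h |

* the best flask by amount of target, in percent of the starting material charged; "all alike" if 1.5 percentage points covers them all (cedar / oak / maple / ash / all alike)
* amount of target at the end, in percent of the starting material charged, cedar
* amount of target at the end, in percent of the starting material charged, oak
* amount of target at the end, in percent of the starting material charged, maple
* amount of target at the end, in percent of the starting material charged, ash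

- at 20 °C the constants are as listed, elsewhere as the activation energies and enthalpies make them

Starting material is charged in a smaller amount than partner, and its balance is short: each target formed is one starting material gone. With partner held at its opening value the first step is pseudo-first-order, and the share of starting material turned per unit time is the rate constant at the flask's temperature times that partner. We multiply this by the time:

oak: 0.283%

We call this the forward number: the share of the starting material that the opening rate would turn into target in the time if it did not slow. In oak it is so small that too little is used to slow the rate much, and we take it as our reckoning for oak.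

Cedar is different:

cedar: 26.2%

In cedar the rate falls on three counts, and we estimate each factor for the end of the time.

starting material going: 0.769

partner taken by all three steps, at their opening pace: 0.687

backward run, with the equilibrium constant at 16.7 L mol⁻¹: 0.935

Multiplied, these put cedar's closing rate at 0.494 of the opening one. Averaging that with the opening rate gives a mean factor of 0.747, so we reckon cedar at 19.6%.

In the two warm flasks the reckoning stops being useful:

ash: 962%

maple: 18065%

Both are far above the whole charge, so the opening rate says little about where these two flasks end. We can say that the equilibrium constant is smaller in maple, at 2.01 L mol⁻¹, than in ash, at 5.2 L mol⁻¹, and so we expect ash above maple.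

The forecast names ash, with cedar at 19.6%, oak at 0.28%, maple at 29.5% and ash at 45.7%, and it holds that “Cedar and oak are kinetically limited”.

The simulation names ash, with cedar at 19.6%, oak at 0.282%, maple at 29.5% and ash at 45.7%. Oak's reading lies beside its forward number of 0.283%, and cedar's beside our reckoned 19.6%. Maple's forward number of 18065% is far beyond what it reads, and the main reason is the backward run from target: the same maple flask without that run gives 100% against 29.5%. Oak left until 80.0 h has a forward number of 2.83%, and that flask reads 2.73%.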